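Ring A is disconnected at C2–C3, which reduces the labdane to a carvone-derived ring B cyclohexanone. The key step, a samarium diiodide pinacol cyclisation, forms C2–C3, closes ring A as the trans-decalin and sets both carbinol centres in one operation. It exploits the cis-2,3-diol of ring A, whose chair keeps C2–O equatorial and C3–O axial because an axial C2–O would meet the axial methyls on C10 and C4. The precursor is a keto dialdehyde: ring B with C5 and C10 already set, CH2CHO on C10, CMe2CHO on C5 and the C7 isopropenyl director. The C9 ketone later receives the side chain.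

Key step: step 4

Remark: labdane numbering is used throughout; "methyl face" is the face carrying the C10 methyl (C20) and "H face" the opposite face, which carries H5; the target is taken as drawn, (2S,3R,5S,9R,10S,13E), which is the ent-labdane series.

Step 1
Reactants: 1 (S)-carvone; 2 methyl isobutyrate; 3 methyl bromoacetate
Product: 6 keto diester, via ester lithium enolate 4 (not isolated), via Michael-adduct lithium enolate 5 (not isolated)
Conditions: LiN(iPr)2 (1.1 equiv), 2, THF, −78 °C; add 1, −78 → 0 °C; then DMPU, 3, −78 °C → rt
Reagents that add atoms: none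
Why: Tandem Michael addition–enolate alkylation, in which the kinetic 1,2-adduct of the hindered ester enolate reverts on warming to the conjugate adduct formed by axial attack anti to the C7 isopropenyl group (sets C5), and the regiodefined enolate 5 is then alkylated by the reactive bromoacetate on the face anti to the bulky C5 substituent (sets C10, CH2CO2Me trans to the C5 chain).

Step 2
Reactants: 6 keto diester
Product: 7 triol
Conditions: LiAlH4, THF, 0 °C → reflux
Reagents that add atoms: none
Why: Hydride reduction of both esters and the ketone, the new C9 carbinol being an inconsequential epimer mixture because it is re-oxidised in step 3.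

Step 3
Reactants: 7 triol
Product: 8 keto dialdehyde
Conditions: (COCl)2, DMSO (excess), CH2Cl2, −78 °C; Et3N, −78 → 0 °C; crude 8 used at once
Reagents that add atoms: none
Why: Swern oxidation with excess reagent converts all three hydroxyls into alkoxysulfonium salts before base is added, so both aldehydes and the ketone are released together without lactol formation, and no stereocentre is at risk because C10 and C4 are quaternary and C5 is not alpha to a carbonyl.

Step 4
Reactants: 8 keto dialdehyde
Product: 9 diol ketone
Conditions: SmI2 (2.5 equiv), t-BuOH (2 equiv), THF, −78 °C → rt, slow addition of 8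
Reagents that add atoms: none
Why: SmI2 (divalent samarium) transfers one electron to the unhindered C2 aldehyde, the ketyl adds to the samarium-activated C3 aldehyde and a second electron reduces the alkoxy radical to the diolate, which is the known intramolecular pinacol coupling of 1,6-dialdehydes to cis-cyclohexane-1,2-diols. Ring A closes in the 6-exo-trig mode through a chair in which the C10 and C5 chains are both equatorial on ring B, so the trans ring fusion already fixed by C5 and C10 is kept. C2 and C3 are set together: one trivalent samarium bridging both oxygens holds them syn and gives the cis diol. Of the two cis chairs, the one with C2–O axial suffers 1,3-diaxial contacts with the axial methyls on C10 and C4, so C2–O should go equatorial and C3–O axial, both on the H face. The step needs selectivity for the two aldehydes over the C9 ketone and the isopropenyl group, which is secured by the much faster reduction of aldehydes by SmI2 in THF without HMPA and by the inability of either ketyl to reach C9 from the reacting conformer.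

Step 5
Reactants: 9 diol ketone
Product: 10 acetonide ketone
Conditions: Me2C(OMe)2, PPTS (cat.), CH2Cl2, rt
Reagents that add atoms: 2,2-dimethoxypropane, COC(C)(C)OC
Why: Acid-catalysed transacetalisation, which only a cis-1,2-diol on the cyclohexane undergoes readily, so any trans diol from step 4 stays a polar diol and is removed here.

Step 6
Reactants: 10 acetonide ketone
Product: 11 8-methyl ketone
Conditions: LiN(iPr)2, THF, −78 °C; MeI, −78 → 0 °C
Reagents that add atoms: iodomethane, CI
Why: Kinetic enolate alkylation at C8, the only enolisable position of the ketone because C10 is quaternary, with the C8 configuration irrelevant since C8 becomes sp2 in step 7.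

Step 7
Reactants: 11 8-methyl ketone
Product: 14 enone, via methoxy hydroperoxide 12 (not isolated), via 7-acetate 13 (not isolated)
Conditions: O3, CH2Cl2/MeOH, −78 °C; then Ac2O, Et3N, DMAP (cat.), 0 °C → rt; then DBU, rt
Reagents that add atoms: none
Why: Ozonolysis in methanol traps the carbonyl oxide as the methoxy hydroperoxide, its peracetate undergoes Criegee rearrangement with migration of C7 to oxygen with retention, and the resulting beta-acetoxy ketone loses acetic acid by E1cB elimination to give the conjugated 8-methyl-7-en-9-one.

Step 8
Reactants: 14 enone; 15 2-(2-bromoethyl)-2-methyl-1,3-dioxolane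
Product: 17 tertiary allylic alcohol, via Grignard reagent 16 (not isolated)
Conditions: 15, Mg, THF, rt; then CeCl3 (anhydrous), THF, −78 °C; 14, −78 → 0 °C
Reagents that add atoms: none
Why: Grignard 1,2-addition promoted by CeCl3, which suppresses conjugate addition at C7 and reduction at the hindered, non-enolisable C9 carbonyl, the configuration of the new carbinol being irrelevant because C9 becomes sp2 in step 9.

Step 9
Reactants: 17 tertiary allylic alcohol
Product: 18 8-en-7-one
Conditions: pyridinium chlorochromate (C5H5NH[CrO3Cl]), 4 Å molecular sieves, CH2Cl2, rt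
Reagents that add atoms: pyridinium chlorochromate, c1cc[nH+]cc1.[O-][Cr](=O)(=O)Cl
Why: Babler–Dauben oxidative 1,3-transposition, in which the tertiary allylic chromate ester undergoes a [3,3]-sigmatropic shift to the C7 chromate that is then oxidised to the ketone, leaving the side chain on C9 of a tetrasubstituted 8-ene.

Step 10
Reactants: 18 8-en-7-one
Product: 20 enol triflate, via lithium 7-enolate 19 (not isolated)
Conditions: Li (2.2 equiv), NH3/THF, t-BuOH (1 equiv), −78 °C; evaporate NH3; PhNTf2, THF, 0 °C → rt
Reagents that add atoms: N-phenylbis(trifluoromethanesulfonimide), O=S(=O)(N(c1ccccc1)S(=O)(=O)C(F)(F)F)C(F)(F)F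
Why: Birch-type dissolving-metal reduction of the enone followed by regiospecific O-triflation of the lithium enolate, C9 being set by axial protonation of the beta-carbanion on the H face, anti to the axial C10 methyl, which leaves the side chain equatorial as in the trans-selective reductions of octalones.

Step 11
Reactants: 20 enol triflate
Product: 21 7-ene bis-acetal
Conditions: Pd(OAc)2 (cat.), PPh3, HCO2H, Bu3N, DMF, 60 °C
Reagents that add atoms: none
Why: Palladium-catalysed formate hydrogenolysis of the enol triflate (oxidative addition to zerovalent palladium, formate exchange, decarboxylation, reductive elimination) replaces OTf by H without moving the 7,8-double bond or touching C9.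

Step 12
Reactants: 21 7-ene bis-acetal
Product: 22 diol methyl ketone
Conditions: 1 M aq. HCl, THF, rt
Reagents that add atoms: water, O
Why: Acid-catalysed acetal hydrolysis removes the acetonide and the dioxolane in one operation, the trisubstituted 7-ene being stable to dilute acid at room temperature.

Step 13
Reactants: 22 diol methyl ketone
Product: 23 E-enoate
Conditions: (EtO)2P(O)CH2CO2Et, NaH (slightly less than the phosphonate), THF, 0 → 50 °C
Reagents that add atoms: triethyl phosphonoacetate, CCOC(=O)CP(=O)(OCC)OCC
Why: Horner–Wadsworth–Emmons olefination with the preformed phosphonate anion, which is too weak a base to deprotonate the free diol and is E-selective for a methyl alkyl ketone, the minor Z isomer being removed by chromatography.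

Step 14
Reactants: 23 E-enoate
Product: 24 triol
Conditions: iBu2AlH (excess), CH2Cl2, −78 → 0 °C
Reagents that add atoms: none
Why: 1,2-Reduction of the conjugated ester by the aluminium hydride gives the allylic alcohol without touching either double bond.

Step 15
Reactants: 24 triol
Product: 25 target
Conditions: Ac2O (2.1 equiv), pyridine, CH2Cl2, 0 °C
Reagents that add atoms: acetic anhydride, CC(=O)OC(C)=O
Why: Selective acylation in which the primary allylic C15 hydroxyl and the equatorial C2 hydroxyl react, whereas the axial C3 hydroxyl, neopentyl to the C4 gem-dimethyl group and 1,3-diaxial to H1 and H5, stays free with a limiting amount of anhydride at low temperature.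

Compound list
1 | (S)-(+)-carvone | CC1=CC[C@@H](CC1=O)C(C)=C | starting material
2 | methyl isobutyrate | COC(=O)C(C)C | starting material
3 | methyl bromoacetate | COC(=O)CBr | starting material
4 | lithium enolate of methyl isobutyrate | COC(O[Li])=C(C)C | intermediate
5 | lithium enolate of the Michael adduct (C9–C10 enolate; CMe2CO2Me on C5 anti to the C7 isopropenyl) | CC1=C(O[Li])C[C@@H](C(C)=C)C[C@@H]1C(C)(C)C(=O)OC | intermediate
6 | keto diester: methyl 2-[2-(2-methoxy-2-oxoethyl)-2-methyl-3-oxo-5-(prop-1-en-2-yl)cyclohexyl]-2-methylpropanoate; C5 chain anti to the C7 isopropenyl, CH2CO2Me on C10 anti to the C5 chain | COC(=O)C[C@@]1(C)C(=O)C[C@@H](C(C)=C)C[C@@H]1C(C)(C)C(=O)OC | intermediate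
7 | triol: 6 with both esters reduced to CH2OH and C9 reduced to CHOH (C9 epimer mixture) | OCC[C@@]1(C)C(O)C[C@@H](C(C)=C)C[C@@H]1C(C)(C)CO | intermediate
8 | keto dialdehyde: ring B cyclohexanone (C9=O) with CH3 and CH2CHO on C10, CMe2CHO on C5, isopropenyl on C7; configuration as in 6 | O=CC[C@@]1(C)C(=O)C[C@@H](C(C)=C)C[C@@H]1C(C)(C)C=O | intermediate
9 | diol ketone: trans-decalin (H5 anti to C20), 2,3-cis-diol on the H face (2-OH equatorial, 3-OH axial), 9-ketone, 7-isopropenyl axial on the H face | O=C1C[C@@H](C(C)=C)C[C@@H]2C(C)(C)[C@@H](O)[C@@H](O)C[C@@]12C | intermediate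
10 | acetonide ketone: 2,3-O-isopropylidene derivative of 9 | O=C1C[C@@H](C(C)=C)C[C@@H]2C(C)(C)[C@@H](OC(C)(C)O3)[C@@H]3C[C@@]12C | intermediate
11 | 8-methyl ketone: 10 methylated at C8 (C8 epimer mixture) | O=C1C(C)[C@@H](C(C)=C)C[C@@H]2C(C)(C)[C@@H](OC(C)(C)O3)[C@@H]3C[C@@]12C | intermediate
12 | methoxy hydroperoxide: 11 with C7–C(CH3)(OCH3)OOH in place of the isopropenyl group | O=C1C(C)[C@@H](C(C)(OC)OO)C[C@@H]2C(C)(C)[C@@H](OC(C)(C)O3)[C@@H]3C[C@@]12C | intermediate
13 | 7-acetate: 7-acetoxy-8-methyl-9-ketone acetonide, OAc axial on the H face (retention at C7) | O=C1C(C)[C@@H](OC(C)=O)C[C@@H]2C(C)(C)[C@@H](OC(C)(C)O3)[C@@H]3C[C@@]12C | intermediate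
14 | enone: 8-methyl-7-en-9-one acetonide (C7=C8–C9=O) | O=C1C(C)=CC[C@@H]2C(C)(C)[C@@H](OC(C)(C)O3)[C@@H]3C[C@@]12C | intermediate
15 | 2-(2-bromoethyl)-2-methyl-1,3-dioxolane | CC1(CCBr)OCCO1 | starting material
16 | Grignard reagent: [2-(2-methyl-1,3-dioxolan-2-yl)ethyl]magnesium bromide | CC1(CC[Mg]Br)OCCO1 | intermediate
17 | tertiary allylic alcohol: 9-hydroxy-8-methyl-7-ene carrying the C11–C13 dioxolane chain on C9 (C9 configuration not defined), 2,3-acetonide | CC4(CCC1(O)C(C)=CC[C@@H]2C(C)(C)[C@@H](OC(C)(C)O3)[C@@H]3C[C@@]12C)OCCO4 | intermediate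
18 | 8-en-7-one: C7=O, C8(CH3)=C9 bearing the dioxolane chain, 2,3-acetonide | CC4(CCC1=C(C)C(=O)C[C@@H]2C(C)(C)[C@@H](OC(C)(C)O3)[C@@H]3C[C@@]12C)OCCO4 | intermediate
19 | lithium 7-enolate: C7(OLi)=C8, H9 on the H face, side chain equatorial on the methyl face | CC4(CC[C@@H]1C(C)=C(O[Li])C[C@@H]2C(C)(C)[C@@H](OC(C)(C)O3)[C@@H]3C[C@@]12C)OCCO4 | intermediate
20 | enol triflate: 7-(trifluoromethanesulfonyloxy)-7-ene, C9 as in 19 | CC4(CC[C@@H]1C(C)=C(OS(=O)(=O)C(F)(F)F)C[C@@H]2C(C)(C)[C@@H](OC(C)(C)O3)[C@@H]3C[C@@]12C)OCCO4 | intermediate
21 | 7-ene bis-acetal: 14,15-dinorlabd-7-ene with the 13-ketone as dioxolane and the 2,3-diol as acetonide | CC4(CC[C@@H]1C(C)=CC[C@@H]2C(C)(C)[C@@H](OC(C)(C)O3)[C@@H]3C[C@@]12C)OCCO4 | intermediate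
22 | diol methyl ketone: 2,3-dihydroxy-14,15-dinorlabd-7-en-13-one, both hydroxyls on the H face | CC(=O)CC[C@@H]1C(C)=CC[C@@H]2C(C)(C)[C@@H](O)[C@@H](O)C[C@@]12C | intermediate
23 | E-enoate: ethyl 2,3-dihydroxylabda-7,13E-dien-15-oate | CCOC(=O)/C=C(\C)CC[C@@H]1C(C)=CC[C@@H]2C(C)(C)[C@@H](O)[C@@H](O)C[C@@]12C | intermediate
24 | triol: labda-7,13E-diene-2,3,15-triol, 2-OH equatorial and 3-OH axial on the H face | OC/C=C(\C)CC[C@@H]1C(C)=CC[C@@H]2C(C)(C)[C@@H](O)[C@@H](O)C[C@@]12C | intermediate
25 | target: (2S,3R,5S,9R,10S,13E)-labda-7,13-diene-2,3,15-triol 2,15-diacetate | CC(=O)OC/C=C(\C)CC[C@@H]1C(C)=CC[C@@H]2C(C)(C)[C@@H](O)[C@@H](OC(C)=O)C[C@@]12C | target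

Total step count: 15. Longest linear sequence: 15 steps, from (S)-carvone 1.

Steps most likely to fail

Step 4. The free C9 ketone may be drawn into the carbonyl chemistry: ketone–aldehyde coupling through the conformer with the C5 chain axial, over-reduction, or aldol loss of the keto dialdehyde before it couples. The fallback takes C9 out of the carbonyl manifold before the aldehydes exist. It sets out from keto diester 6 and returns at acetonide ketone 10.
- TMSOCH2CH2OTMS with catalytic TMSOTf in CH2Cl2 at low temperature should convert 6 into the dioxolane diester F1.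
- LiAlH4 should reduce it to the dioxolane diol F2.
- Swern oxidation should give the dioxolane dialdehyde F3, which carries no other reducible or enolisable carbonyl.
- The ring closure can then be driven with the stronger SmI2/HMPA system to the dioxolane cis-diol F4.
- TsOH in acetone/Me2C(OMe)2 should exchange the dioxolane for the ketone and capture the diol as its acetonide, giving 10.

Step 1. The ester enolate may add 1,2 to the alpha-substituted enone, or the crowded enolate 5 may be protonated by the bromoacetate instead of alkylated. The fallback separates the two bond formations. It sets out from 1 and returns at 6.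
- Mukaiyama–Michael addition of the purchased silyl ketene acetal Me2C=C(OMe)OSiMe3 under catalytic TMSOTf in CH2Cl2 at −78 °C, anti to the isopropenyl group, should give the isolable trimethylsilyl enol ether F5.
- MeLi in THF should release the regiodefined lithium enolate 5 from it.
- Alkylation with 3 in the presence of DMPU should then give 6.

Step 8. Addition to the neopentyl C9 carbonyl may be outrun by conjugate addition at C7 or by hydride transfer from the Grignard reagent. The fallback attaches the chain by cross-coupling instead of carbonyl addition and bypasses steps 8 and 9. It sets out from enone 14 and returns at 18.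
- Conjugate reduction of 14 with K[sBu3BH] in THF at −78 °C and trapping of the enolate with PhNTf2 should give the C9 enol triflate F6.
- Fe(acac)3-catalysed cross-coupling with Grignard reagent 16 in THF/NMP should give the 8-ene F7.
- Allylic oxidation at C7 with CrO3/3,5-dimethylpyrazole in CH2Cl2 should give 18.

Further compounds
F1 | step 4 | dioxolane diester: 6 with the C9 ketone as ethylene ketal | COC(=O)C[C@@]1(C)C2(OCCO2)C[C@@H](C(C)=C)C[C@@H]1C(C)(C)C(=O)OC
F2 | step 4 | dioxolane diol: F1 with both esters reduced to CH2OH | OCC[C@@]1(C)C2(OCCO2)C[C@@H](C(C)=C)C[C@@H]1C(C)(C)CO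
F3 | step 4 | dioxolane dialdehyde: 8 with the C9 ketone as ethylene ketal | O=CC[C@@]1(C)C2(OCCO2)C[C@@H](C(C)=C)C[C@@H]1C(C)(C)C=O
F4 | step 4 | dioxolane cis-diol: 9 with the C9 ketone as ethylene ketal | C1COC2(O1)C[C@@H](C(C)=C)C[C@@H]3C(C)(C)[C@@H](O)[C@@H](O)C[C@@]23C
F5 | step 1 | trimethylsilyl enol ether of the Michael adduct (C9–C10 enol ether, C5 chain anti to the isopropenyl) | CC1=C(O[Si](C)(C)C)C[C@@H](C(C)=C)C[C@@H]1C(C)(C)C(=O)OC
F6 | step 8 | C9 enol triflate: 9-(trifluoromethanesulfonyloxy)-8-methyl-8-ene acetonide | FC(F)(F)S(=O)(=O)OC1=C(C)CC[C@@H]2C(C)(C)[C@@H](OC(C)(C)O3)[C@@H]3C[C@@]12C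
F7 | step 8 | 8-ene: tetrasubstituted C8=C9 olefin carrying the dioxolane chain on C9, 2,3-acetonide | CC4(CCC1=C(C)CC[C@@H]2C(C)(C)[C@@H](OC(C)(C)O3)[C@@H]3C[C@@]12C)OCCO4
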